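**Plan**
1. Retrosynthesis (germacrane locants): cut the O8–angeloyl ester and C11=C13. Then cut C5–C6 and O6–C12 in one event, then C7–C8 (aldol), C2–C3 (aldol) and C9–C10 (alkylation of a lactic acid template).
2. Enabling feature: C6 is the allylic carbinol carbon next to the Z-C4=C5 alkene of the ten-membered ring. It is also the γ-carbon of the lactone ring O6–C6–C7–C11–C12. A C5 alkenyl-metal adding to a C6 aldehyde therefore gives an alkoxide 1,4 to the C12 ester, so carbocycle and lactone close together.
3. Forward: the open chain is built from west to east (C10, then C3 and C1, then C8 and C7). Both rings arise in step 15. Methylenation, angelate and deprotection follow.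
4. Stereochemistry: C10 comes from (S)-lactic acid, C3 from a chiral boron enolate, and C1 from C3 by 1,3-anti reduction. C7 and C8 come from a thiazolidinethione auxiliary, and C6 from C7 (Felkin–Anh) during ring closure. The Z alkene comes from a directed anti-carbomagnesiation.
5. Helpers: a cis-dioxolane on O1/O10 serves as turn element and protecting group, with TBS on O3 and TES on O8. They are removed in steps 17 and 19.

Key step: step 15

Numbering remark: C1–C15 are the germacrane locants of the target (C6 lactone carbinol, C8 angelate carbon, C10 tertiary carbinol, C12 lactone carbonyl). O-n is the oxygen on C-n.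

Assumption: enol diisopinocampheylborinates of methyl ketones are taken to attack the aldehyde face opposite to the one chosen by the allylborane of the same pinene series. This assigns (+)-Ipc2BCl to the (3S)-carbinol. Both antipodes of the reagent are commercial.

**Route**

Step 1
Reactants: 1 (S)-lactic acid; 2 pivalaldehyde
Product: 3 (2S,5S)-2-tert-butyl-5-methyl-1,3-dioxolan-4-one (cis)
Conditions: p-TsOH (cat.), H2SO4 (cat.), pentane, reflux, Dean–Stark; crystallisation from pentane, −78 °C
Reagents that add atoms: none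
Why: Acid-catalysed acetalisation of the α-hydroxy acid (first stage of the Seebach self-regeneration of stereocentres); the lactic acid centre biases the new acetal centre and the cis isomer is purified by crystallisation.

Step 2
Reactants: 3 (2S,5S)-2-tert-butyl-5-methyl-1,3-dioxolan-4-one; 4 allyl bromide
Product: 5 (2S,5R)-5-allyl-2-tert-butyl-5-methyl-1,3-dioxolan-4-one
Conditions: LiN(i-Pr)2, THF, −78 °C; then 4, −78 → −20 °C
Reagents that add atoms: none
Why: Seebach enolate alkylation; the tert-butyl group shields one face of the planar enolate, so the allyl group enters trans to it and sets the quaternary carbinol centre C10 (R) with overall retention.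

Step 3
Reactants: 5 (2S,5R)-5-allyl-2-tert-butyl-5-methyl-1,3-dioxolan-4-one
Product: 6 (R)-3-hydroxy-3-methylhex-5-en-2-one
Conditions: MeLi (1.05 equiv), Et2O, −78 °C; then H2O
Reagents that add atoms: methyllithium [Li]C
Why: 1,2-Addition of an organolithium to the lactone-type carbonyl gives a cyclic hemiketal alkoxide that resists a second addition and collapses on work-up to the methyl ketone with loss of pivalaldehyde; C10 bears no hydrogen and cannot epimerise.

Step 4
Reactants: 6 (R)-3-hydroxy-3-methylhex-5-en-2-one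
Product: 7 (R)-3-methyl-3-(triethylsilyloxy)hex-5-en-2-one
Conditions: TESOTf, 2,6-lutidine, CH2Cl2, −78 → 0 °C
Reagents that add atoms: triethylsilyl triflate CC[Si](CC)(CC)OS(=O)(=O)C(F)(F)F
Why: Silyl triflate silylation of a hindered tertiary alcohol, which keeps the hydroxyl from binding the borane in the aldol step.

Step 5
Reactants: 8 propargyl alcohol
Product: 9 (Z)-3-iodo-2-methylprop-2-en-1-ol
Conditions: MeMgBr (2.5 equiv), CuI (10 mol %), THF, −10 °C → rt; then I2, THF, 0 °C
Reagents that add atoms: methylmagnesium bromide C[Mg]Br; iodine II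
Why: Copper-catalysed, alkoxide-directed anti-carbomagnesiation gives a five-membered alkenylmagnesium alkoxide with the C–Mg bond cis to the carbinol carbon, and iodinolysis with retention fixes the Z-iodoalkene.

Step 6
Reactants: 9 (Z)-3-iodo-2-methylprop-2-en-1-ol
Product: 10 (Z)-3-iodo-2-methylprop-2-enal
Conditions: MnO2, CH2Cl2, rt, dark; used at once
Reagents that add atoms: none
Why: Neutral allylic oxidation with MnO2, which should leave the Z geometry untouched.

Step 7
Reactants: 7 (R)-3-methyl-3-(triethylsilyloxy)hex-5-en-2-one; 10 (Z)-3-iodo-2-methylprop-2-enal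
Product: 11 (4R,7S,8Z)-7-hydroxy-9-iodo-4,8-dimethyl-4-(triethylsilyloxy)nona-1,8-dien-5-one
Conditions: (+)-Ipc2BCl, Et3N, Et2O, 0 °C; then 10, −78 → −20 °C; then H2O2, pH 7 buffer, MeOH, 0 °C
Reagents that add atoms: none
Why: Paterson boron aldol reaction; only the methyl side of 7 can enolise, and the isopinocampheyl ligands should direct the enol borinate to the si face of 10 to set C3 (S).

Step 8
Reactants: 11 (4R,7S,8Z)-7-hydroxy-9-iodo-4,8-dimethyl-4-(triethylsilyloxy)nona-1,8-dien-5-one
Product: 13 (4R,5S,7S,8Z)-9-iodo-4,8-dimethylnona-1,8-diene-4,5,7-triol, via anti-diol TES ether 12 (not isolated)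
Conditions: Me4NBH(OAc)3, MeCN/AcOH (1:1), −25 °C; then 2 M HCl, 0 °C → rt
Reagents that add atoms: none
Why: Evans–Saksena reduction; the C3 hydroxyl binds the acyloxyborohydride and delivers hydride through a chair to set C1 (S) 1,3-anti to C3, and aqueous acid then removes the tertiary TES group.

Step 9
Reactants: 13 (4R,5S,7S,8Z)-9-iodo-4,8-dimethylnona-1,8-diene-4,5,7-triol
Product: 14 (2S,3Z)-1-[(4S,5R)-5-allyl-2,2,5-trimethyl-1,3-dioxolan-4-yl]-4-iodo-3-methylbut-3-en-2-ol
Conditions: Me2C(OMe)2, acetone, PPTS (cat.), rt (equilibrating)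
Reagents that add atoms: 2,2-dimethoxypropane COC(C)(C)OC
Why: Ketalisation under thermodynamic control should favour the dioxolane on the vicinal O1/O10 diol over the twist-boat dioxane of the 1,3-anti diol; because the diol is erythro, the C2 and C9 arms become cis on the new ring.

Step 10
Reactants: 14 (2S,3Z)-1-[(4S,5R)-5-allyl-2,2,5-trimethyl-1,3-dioxolan-4-yl]-4-iodo-3-methylbut-3-en-2-ol
Product: 15 tert-butyldimethylsilyl ether of 14 at O3
Conditions: TBSOTf, 2,6-lutidine, CH2Cl2, −78 °C
Reagents that add atoms: tert-butyldimethylsilyl triflate CC(C)(C)[Si](C)(C)OS(=O)(=O)C(F)(F)F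
Why: Standard silyl triflate protection of the only free hydroxyl, at a temperature the ketal tolerates.

Step 11
Reactants: 15 tert-butyldimethylsilyl ether of 14 at O3
Product: 16 2-{(4R,5S)-5-[(2S,3Z)-2-(tert-butyldimethylsilyloxy)-4-iodo-3-methylbut-3-en-1-yl]-2,2,4-trimethyl-1,3-dioxolan-4-yl}acetaldehyde (C8 aldehyde)
Conditions: OsO4 (2 mol %), NaIO4, 2,6-lutidine, dioxane/H2O (3:1), rt
Reagents that add atoms: sodium periodate [Na+].[O-]I(=O)(=O)=O
Why: Lemieux–Johnson cleavage; the monosubstituted alkene is osmylated much faster than the hindered, electron-poor trisubstituted iodoalkene.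

Step 12
Reactants: 17 (S)-4-benzyl-1,3-thiazolidine-2-thione; 18 monomethyl succinate
Product: 19 methyl 4-[(4S)-4-benzyl-2-thioxo-1,3-thiazolidin-3-yl]-4-oxobutanoate
Conditions: DCC, DMAP (cat.), CH2Cl2, 0 °C → rt
Reagents that add atoms: none
Why: Carbodiimide (Steglich-type) N-acylation of the auxiliary by the free acid end of the half ester.

Step 13
Reactants: 16 C8 aldehyde; 19 methyl 4-[(4S)-4-benzyl-2-thioxo-1,3-thiazolidin-3-yl]-4-oxobutanoate
Product: 21 methyl (3S,4R)-3-{[(4S)-4-benzyl-2-thioxo-1,3-thiazolidin-3-yl]carbonyl}-4-(triethylsilyloxy)-5-{(4R,5S)-5-[(2S,3Z)-2-(tert-butyldimethylsilyloxy)-4-iodo-3-methylbut-3-en-1-yl]-2,2,4-trimethyl-1,3-dioxolan-4-yl}pentanoate, via syn-aldol adduct 20 (not isolated)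
Conditions: 19, TiCl4, i-Pr2NEt, NMP, CH2Cl2, 0 °C; then 16, −78 °C; cold aq. NH4Cl; crude 20, TESOTf, 2,6-lutidine, CH2Cl2, −78 °C
Reagents that add atoms: triethylsilyl triflate CC[Si](CC)(CC)OS(=O)(=O)C(F)(F)F
Why: Crimmins titanium aldol reaction; the chlorotitanium Z-enolate reacts through the non-chelated chair (Evans-syn sense), the benzyl group sets C7 (S) and C8 (R), and the γ-hydroxy ester is silylated unpurified before it can lactonise onto C12.

Step 14
Reactants: 21 TES-protected aldol adduct
Product: 22 methyl (3S,4R)-3-formyl-4-(triethylsilyloxy)-5-{(4R,5S)-5-[(2S,3Z)-2-(tert-butyldimethylsilyloxy)-4-iodo-3-methylbut-3-en-1-yl]-2,2,4-trimethyl-1,3-dioxolan-4-yl}pentanoate (seco iodo aldehyde)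
Conditions: i-Bu2AlH, CH2Cl2, −78 °C (added until the yellow colour fades); aq. potassium sodium tartrate
Reagents that add atoms: none
Why: Direct hydride reduction of the activated N-acylthiazolidinethione to the aldehyde, which at −78 °C should be much faster than attack on the methyl ester.

Step 15
Reactants: 22 seco iodo aldehyde
Product: 24 (4Z)-3-(tert-butyldimethylsilyloxy)-1,10-(isopropylidenedioxy)-8-(triethylsilyloxy)-13-norgermacr-4-en-12,6-olide (trans-fused lactone; all stereocentres as in 32), via macrocyclic hydroxy ester 23 (not isolated)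
Conditions: CrCl2 (15 equiv), NiCl2 (1 mol % of the CrCl2), degassed DMSO/THF (3:1), slow addition of 22 (final 2 mM), rt; aq. Na2EDTA; then PPTS (cat.), benzene, 40 °C to complete lactonisation
Reagents that add atoms: none
Why: Zerovalent nickel inserts into the C5–I bond with retention, transmetalation to trivalent chromium gives the Z-alkenylchromium reagent, this adds to the C6 aldehyde, and the O6 chromium alkoxide, lying 1,4 to the C12 methyl ester, expels methoxide. The closest known reaction type is the intramolecular Nozaki–Hiyama–Kishi reaction used for nine- and ten-membered carbocycles, joined to the lactonisation known from chromium-mediated additions to γ-oxo esters. The ten-membered ring closes in a 10-exo-trig mode and the lactone in a 5-exo-trig mode. C6 (S) is set by Felkin–Anh control from C7: C5 attacks anti to the bulky C8 branch, an arrangement the forming ring can accommodate, and this places O6 syn to the C11 arm so that the trans-fused lactone can form. The step needs aldehyde-over-ester chemoselectivity, retention of the Z alkene and ring closure over oligomerisation: the first is inherent to alkenylchromium reagents, the second to trisubstituted iodoalkenes, and the third is secured by slow addition at high dilution and by two turn elements, the Z-C4=C5 alkene and the cis-dioxolane on C1/C10, which hold C5 near C6.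

Step 16
Reactants: 24 protected 13-nor lactone
Product: 27 (4Z)-3-(tert-butyldimethylsilyloxy)-1,10-(isopropylidenedioxy)-8-(triethylsilyloxy)germacra-4,11(13)-dien-12,6-olide (all stereocentres as in 32), via Mannich base 25 (not isolated), via trimethylammonium iodide 26 (not isolated)
Conditions: LiN(i-Pr)2, THF, −78 °C; CH2=NMe2+ I−, −78 °C → rt; then MeI, THF/MeOH, rt; then aq. NaHCO3, CH2Cl2, rt
Reagents that add atoms: N,N-dimethylmethyleneiminium iodide C=[N+](C)C.[I-]; iodomethane CI (stays in 26 only)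
Why: α-Methylenation by the Eschenmoser-salt Mannich reaction of the lactone enolate, N-methylation and Hofmann-type elimination; the C11 centre formed on the way is destroyed again and no leaving group sits β to the enolate.

Step 17
Reactants: 27 protected α-methylene lactone
Product: 28 (4Z)-3-(tert-butyldimethylsilyloxy)-8-hydroxy-1,10-(isopropylidenedioxy)germacra-4,11(13)-dien-12,6-olide (all stereocentres as in 32)
Conditions: HF·pyridine, pyridine, THF, 0 °C
Reagents that add atoms: none
Why: Selective fluoride desilylation; the secondary TES ether is far more labile than the TBS ether, and the buffered medium should spare the ketal and the α-methylene lactone.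

Step 18
Reactants: 28 C8 alcohol; 29 angelic acid
Product: 31 (4Z)-8-angeloyloxy-3-(tert-butyldimethylsilyloxy)-1,10-(isopropylidenedioxy)germacra-4,11(13)-dien-12,6-olide (all stereocentres as in 32), via mixed anhydride 30 (not isolated)
Conditions: 29, 2,4,6-Cl3C6H2COCl, Et3N, toluene, rt; then 28, 80 °C
Reagents that add atoms: 2,4,6-trichlorobenzoyl chloride O=C(Cl)c1c(Cl)cc(Cl)cc1Cl (stays in 30 only)
Why: Yamaguchi-type mixed-anhydride esterification without a nucleophilic catalyst, the variant known to transfer the angeloyl group without Z to E isomerisation; the alcohol reacts in neutral form, which should avoid translactonisation to O8.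

Step 19
Reactants: 31 protected angelate
Product: 32 CNP0249520.1, (1S,3S,4Z,6S,7S,8R,10R)-8-angeloyloxy-1,3,10-trihydroxygermacra-4,11(13)-dien-12,6-olide
Conditions: aq. HF (48 %), MeCN, 0 °C → rt
Reagents that add atoms: none
Why: Acidic fluoride deprotection removes the allylic TBS ether and hydrolyses the acetonide in one operation; no stereocentre is touched, and the esters and the α-methylene lactone tolerate the medium.

**Compound list**
1 | (S)-lactic acid | C[C@H](O)C(=O)O | starting material
2 | pivalaldehyde | CC(C)(C)C=O | starting material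
3 | (2S,5S)-2-tert-butyl-5-methyl-1,3-dioxolan-4-one | C[C@@H]1O[C@H](C(C)(C)C)OC1=O | intermediate
4 | allyl bromide | C=CCBr | starting material
5 | (2S,5R)-5-allyl-2-tert-butyl-5-methyl-1,3-dioxolan-4-one | C[C@]1(CC=C)O[C@H](C(C)(C)C)OC1=O | intermediate
6 | (R)-3-hydroxy-3-methylhex-5-en-2-one | CC(=O)[C@](C)(O)CC=C | intermediate
7 | (R)-3-methyl-3-(triethylsilyloxy)hex-5-en-2-one | CC(=O)[C@](C)(O[Si](CC)(CC)CC)CC=C | intermediate
8 | propargyl alcohol | C#CCO | starting material
9 | (Z)-3-iodo-2-methylprop-2-en-1-ol | OC/C(C)=C\I | intermediate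
10 | (Z)-3-iodo-2-methylprop-2-enal | O=C/C(C)=C\I | intermediate
11 | (4R,7S,8Z)-7-hydroxy-9-iodo-4,8-dimethyl-4-(triethylsilyloxy)nona-1,8-dien-5-one | I/C=C(/C)[C@@H](O)CC(=O)[C@](C)(O[Si](CC)(CC)CC)CC=C | intermediate
12 | (4R,5S,7S,8Z)-9-iodo-4,8-dimethyl-4-(triethylsilyloxy)nona-1,8-diene-5,7-diol | I/C=C(/C)[C@@H](O)C[C@H](O)[C@](C)(O[Si](CC)(CC)CC)CC=C | intermediate
13 | (4R,5S,7S,8Z)-9-iodo-4,8-dimethylnona-1,8-diene-4,5,7-triol | I/C=C(/C)[C@@H](O)C[C@H](O)[C@](C)(O)CC=C | intermediate
14 | (2S,3Z)-1-[(4S,5R)-5-allyl-2,2,5-trimethyl-1,3-dioxolan-4-yl]-4-iodo-3-methylbut-3-en-2-ol | I/C=C(/C)[C@@H](O)C[C@@H]1OC(C)(C)O[C@]1(C)CC=C | intermediate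
15 | O3-TBS ether of 14 | I/C=C(/C)[C@@H](O[Si](C)(C)C(C)(C)C)C[C@@H]1OC(C)(C)O[C@]1(C)CC=C | intermediate
16 | C8 aldehyde | I/C=C(/C)[C@@H](O[Si](C)(C)C(C)(C)C)C[C@@H]1OC(C)(C)O[C@]1(C)CC=O | intermediate
17 | (S)-4-benzyl-1,3-thiazolidine-2-thione | S=C1N[C@@H](Cc2ccccc2)CS1 | starting material
18 | monomethyl succinate | COC(=O)CCC(=O)O | starting material
19 | methyl 4-[(4S)-4-benzyl-2-thioxo-1,3-thiazolidin-3-yl]-4-oxobutanoate | COC(=O)CCC(=O)N1[C@@H](Cc2ccccc2)CSC1=S | intermediate
20 | syn-aldol adduct (7S,8R), free O8 hydroxyl | I/C=C(/C)[C@@H](O[Si](C)(C)C(C)(C)C)C[C@@H]1OC(C)(C)O[C@]1(C)C[C@@H](O)[C@H](CC(=O)OC)C(=O)N2[C@@H](Cc3ccccc3)CSC2=S | intermediate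
21 | O8-TES ether of 20 | I/C=C(/C)[C@@H](O[Si](C)(C)C(C)(C)C)C[C@@H]1OC(C)(C)O[C@]1(C)C[C@@H](O[Si](CC)(CC)CC)[C@H](CC(=O)OC)C(=O)N2[C@@H](Cc3ccccc3)CSC2=S | intermediate
22 | seco iodo aldehyde | I/C=C(/C)[C@@H](O[Si](C)(C)C(C)(C)C)C[C@@H]1OC(C)(C)O[C@]1(C)C[C@@H](O[Si](CC)(CC)CC)[C@H](CC(=O)OC)C=O | intermediate
23 | macrocyclic (6S)-hydroxy methyl ester (formed as its chromium alkoxide) | O[C@H]1/C=C(/C)[C@@H](O[Si](C)(C)C(C)(C)C)C[C@@H]2OC(C)(C)O[C@]2(C)C[C@@H](O[Si](CC)(CC)CC)[C@@H]1CC(=O)OC | intermediate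
24 | protected 13-norgermacr-4-en-12,6-olide | O=C1O[C@H]2/C=C(/C)[C@@H](O[Si](C)(C)C(C)(C)C)C[C@@H]3OC(C)(C)O[C@]3(C)C[C@@H](O[Si](CC)(CC)CC)[C@@H]2C1 | intermediate
25 | 11-(dimethylaminomethyl) lactone (Mannich base, aminomethyl trans to C8) | CN(C)C[C@H]1C(=O)O[C@H]2/C=C(/C)[C@@H](O[Si](C)(C)C(C)(C)C)C[C@@H]3OC(C)(C)O[C@]3(C)C[C@@H](O[Si](CC)(CC)CC)[C@H]12 | intermediate
26 | trimethylammonium iodide of 25 | C[N+](C)(C)C[C@H]1C(=O)O[C@H]2/C=C(/C)[C@@H](O[Si](C)(C)C(C)(C)C)C[C@@H]3OC(C)(C)O[C@]3(C)C[C@@H](O[Si](CC)(CC)CC)[C@H]12.[I-] | intermediate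
27 | protected α-methylene lactone | C=C1C(=O)O[C@H]2/C=C(/C)[C@@H](O[Si](C)(C)C(C)(C)C)C[C@@H]3OC(C)(C)O[C@]3(C)C[C@@H](O[Si](CC)(CC)CC)[C@H]12 | intermediate
28 | C8 alcohol | C=C1C(=O)O[C@H]2/C=C(/C)[C@@H](O[Si](C)(C)C(C)(C)C)C[C@@H]3OC(C)(C)O[C@]3(C)C[C@@H](O)[C@H]12 | intermediate
29 | angelic acid, (Z)-2-methylbut-2-enoic acid | C/C=C(/C)C(=O)O | starting material
30 | angelic 2,4,6-trichlorobenzoic anhydride | C/C=C(/C)C(=O)OC(=O)c1c(Cl)cc(Cl)cc1Cl | intermediate
31 | protected angelate | C=C1C(=O)O[C@H]2/C=C(/C)[C@@H](O[Si](C)(C)C(C)(C)C)C[C@@H]3OC(C)(C)O[C@]3(C)C[C@@H](OC(=O)/C(C)=C\C)[C@H]12 | intermediate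
32 | CNP0249520.1 | C=C1C(=O)O[C@H]2/C=C(/C)[C@@H](O)C[C@H](O)[C@](C)(O)C[C@@H](OC(=O)/C(C)=C\C)[C@H]12 | target

**Step count**
Total steps: 19. Longest linear sequence: 16 steps (1–4, 7–11, 13–19).

**Steps most likely to fail**

1. Step 15. Closure of the strained ten-membered ring may be slower than protodemetalation of the alkenylchromium species and intermolecular coupling. Facial selectivity at C6 may also erode, because the β-silyloxy group on C8 opposes the Felkin–Anh preference. The fallback makes C5–C6 intermolecularly and closes the ring at C4=C5 by metathesis. Setting out from 22, vinylmagnesium bromide (THF, −78 → 0 °C) adds to the aldehyde and the alkoxide lactonises to the γ-vinyl lactone F1, at which stage C6 epimers can be separated. Hydrodeiodination with Bu3SnH and Pd(PPh3)4 (cat.) gives the isopropenyl lactone F2. Ring-closing metathesis with the second-generation Grubbs catalyst (toluene, 80 °C, high dilution), in which the ring size should enforce the Z alkene, comes back to the route at 24.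

2. Step 7. Reagent control in methyl ketone boron aldol reactions is only moderate, and the distant C10 centre may oppose it, so facial selectivity at C3 may be poor. The fallback makes both C3 epimers convergent through substrate-directed reductions. Setting out from 7 and 10, the aldol is run with achiral c-Hex2BCl/Et3N and the epimers are separated; the (3S)-epimer is 11. The (3R)-aldol epimer F3 is reduced 1,3-syn (Et2BOMe, NaBH4, THF/MeOH, −78 °C, Narasaka–Prasad reduction) to the syn-diol TES ether F4, which again has (1S). Aqueous HCl gives the (1S,3R)-triol F5. MnO2 oxidises only the allylic C3 alcohol to the hydroxy enone F6. Evans–Saksena reduction, now directed by the C1 hydroxyl, sets (3S) and comes back to the route at 13.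

3. Step 13. The titanium aldolate or the free γ-hydroxy ester may lactonise onto the C12 methyl ester before silylation, which would tie C12 to O8 instead of leaving it for O6. The fallback uses a hindered ester and closes the lactone in a separate operation. Setting out from 17, DCC/DMAP acylation with commercial mono-tert-butyl succinate gives the tert-butyl succinyl thiazolidinethione F7. The same titanium aldol reaction with 16 gives the tert-butyl aldol adduct F8, which cannot lactonise readily, and TESOTf/2,6-lutidine gives its TES ether F9. Reduction with i-Bu2AlH gives the tert-butyl seco aldehyde F10, and CrCl2/NiCl2 under the conditions of step 15 closes the carbocycle to the macrocyclic hydroxy tert-butyl ester F11. TMSOTf/2,6-lutidine followed by citric acid in MeOH gives the hydroxy acid F12, which lactonises on standing and comes back to the route at 24.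

**Further compounds**
F1 | step 15 | γ-vinyl lactone (iodoalkene intact) | I/C=C(/C)[C@@H](O[Si](C)(C)C(C)(C)C)C[C@@H]1OC(C)(C)O[C@]1(C)C[C@@H](O[Si](CC)(CC)CC)[C@@H]2CC(=O)O[C@H]2C=C
F2 | step 15 | isopropenyl lactone (metathesis precursor) | C=C(C)[C@@H](O[Si](C)(C)C(C)(C)C)C[C@@H]1OC(C)(C)O[C@]1(C)C[C@@H](O[Si](CC)(CC)CC)[C@@H]2CC(=O)O[C@H]2C=C
F3 | step 7 | (3R)-aldol epimer of 11 | I/C=C(/C)[C@H](O)CC(=O)[C@](C)(O[Si](CC)(CC)CC)CC=C
F4 | step 7 | syn-diol TES ether (1S,3R) | I/C=C(/C)[C@H](O)C[C@H](O)[C@](C)(O[Si](CC)(CC)CC)CC=C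
F5 | step 7 | (1S,3R)-triol | I/C=C(/C)[C@H](O)C[C@H](O)[C@](C)(O)CC=C
F6 | step 7 | hydroxy enone (C3 ketone) | I/C=C(/C)C(=O)C[C@H](O)[C@](C)(O)CC=C
F7 | step 13 | tert-butyl succinyl thiazolidinethione | CC(C)(C)OC(=O)CCC(=O)N1[C@@H](Cc2ccccc2)CSC1=S
F8 | step 13 | tert-butyl aldol adduct | I/C=C(/C)[C@@H](O[Si](C)(C)C(C)(C)C)C[C@@H]1OC(C)(C)O[C@]1(C)C[C@@H](O)[C@H](CC(=O)OC(C)(C)C)C(=O)N2[C@@H](Cc3ccccc3)CSC2=S
F9 | step 13 | TES ether of F8 | I/C=C(/C)[C@@H](O[Si](C)(C)C(C)(C)C)C[C@@H]1OC(C)(C)O[C@]1(C)C[C@@H](O[Si](CC)(CC)CC)[C@H](CC(=O)OC(C)(C)C)C(=O)N2[C@@H](Cc3ccccc3)CSC2=S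
F10 | step 13 | tert-butyl seco aldehyde | I/C=C(/C)[C@@H](O[Si](C)(C)C(C)(C)C)C[C@@H]1OC(C)(C)O[C@]1(C)C[C@@H](O[Si](CC)(CC)CC)[C@H](CC(=O)OC(C)(C)C)C=O
F11 | step 13 | macrocyclic hydroxy tert-butyl ester | O[C@H]1/C=C(/C)[C@@H](O[Si](C)(C)C(C)(C)C)C[C@@H]2OC(C)(C)O[C@]2(C)C[C@@H](O[Si](CC)(CC)CC)[C@@H]1CC(=O)OC(C)(C)C
F12 | step 13 | macrocyclic hydroxy acid | O[C@H]1/C=C(/C)[C@@H](O[Si](C)(C)C(C)(C)C)C[C@@H]2OC(C)(C)O[C@]2(C)C[C@@H](O[Si](CC)(CC)CC)[C@@H]1CC(=O)O
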